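**Structural features**

The target is oxacyclohentriacontan-2-one, the lactone of 30-hydroxytriacontanoic acid. It is a single 31-membered ring made of the ester oxygen, the carbonyl carbon and an unbroken run of 29 methylene groups. It has no stereocentre, no substituent and no second ring, so neither neighbouring stereocentres nor ring fusions have to be considered. The lactone is the only functional group and the only fragile one: it can be attacked at the carbonyl by hydroxide or alkoxide and enolised at the CH2 next to the carbonyl. The real difficulty is the absence of handles. A 30-carbon chain must be assembled from purchasable pieces, a very large ring must be closed against oligomerisation, and whatever group serves these tasks must vanish without trace. Every CH2–CH2 bond of the chain is equivalent for this purpose, so the bond can be chosen to fit the building blocks. The bond C8–C9 (counted from the carbonyl carbon as C1; C9–C10 in ring locants) divides the chain into a seven-methylene acyl arm and a 22-carbon alkoxy arm. The key step treats C8–C9 as the remnant of a CH2–SO2–CH2 unit in a 32-membered thia-lactone ring (S10 of a 1-oxa-10-thiacyclodotriacontan-2-one), which contracts to the 31-membered ring on loss of SO2.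

**Logic of the disconnections**

11 to 10. No skeletal bond is cut; a C8=C9 double bond is written into the saturated chain. This places a functional group at the one position where the chain is to be stitched, at the price of one clean final operation. The forward step must saturate a disubstituted alkene without touching the lactone. It also erases the alkene geometry, so 10 need not be a single isomer.

10 to 8. The C8=C9 bond is cut and SO2 is inserted between the two carbons, one of which also carries chlorine; the ring grows from 31 to 32 members. A C–C bond in the middle of an unfunctionalised chain thereby becomes two C–S bonds, which are far easier to make, and the forward reaction is driven by loss of a gas. The forward step demands that base removes a proton next to the sulfonyl group and that the carbanion expels chloride before anything irreversible happens at the lactone. The halogen is therefore built into 8 beforehand. A halogen donor in the basic medium would also halogenate the lactone enolate, which forms about as readily as the sulfonyl carbanion.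

8 to 5. The C–Cl bond and both S=O bonds are removed. At the sulfide level the sulfur atom directs chlorination to its own alpha carbons, so the CH2 next to the lactone carbonyl is never at risk. The gain is a precursor with no stereocentre and no reactive group besides ester and sulfide. The forward sequence must introduce one chlorine only and must oxidise the water-sensitive 6 (through 7) without isolating it. Which alpha carbon is chlorinated does not matter.

5 to 4. The S10–C11 bond of the ring is cut, leaving a thiol at the end of the acyl arm and a primary bromide at the end of the alkoxy arm. Thiolate alkylation is the most dependable SN2 pairing available, is irreversible, and runs under a carbonate base that leaves an ester alone. Holding nucleophile and electrophile in one molecule fixes their ratio at one to one. The forward step demands high dilution and exclusion of oxygen.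

4 to 2 + 3. The ester C–O bond is cut. This is the convergent cut: it divides the molecule into a C22 piece and a C8 piece, each simple and bifunctional. The forward step must acylate oxygen in the presence of a free thiol and a primary bromide, which calls for acid-catalysed equilibrium esterification and not an activated acyl donor.

2 to 1. The C–Br bond is traced back to a C–OH bond of a symmetrical diol. The gain is a cheap symmetrical C22 starting material. The demand is that only one of two identical hydroxyl groups reacts.

**Other disconnections considered**

Alternative 1: The cut removes both bonds to the carbonyl carbon (C1–C2 and C1–O), which would be supplied by CO. In the forward direction (28E)-29-iodononacos-28-en-1-ol A1 would be treated with Pd(PPh3)4 under CO with a mild base at high dilution. Zerovalent palladium adds to the C–I bond, CO inserts, and the remote hydroxyl captures the acylpalladium to give (3E)-oxacyclohentriacont-3-en-2-one A2; hydrogenation would then give 11.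
- In its favour: two bonds and the ring are formed in one catalytic operation, the vinyl iodide geometry should carry over to the enoate, and the lactone never meets a strong base. On the last point it is better than the chosen plan, whose key step exposes the lactone to KOt-Bu.
- Equal: both plans end with one hydrogenation of an unsaturated 31-membered lactone, and both need one high-dilution step.
- Against it here: A1 is a 29-carbon chain with two different ends that cannot be bought. Building it needs several C–C couplings and end-group adjustments, more operations than the whole chosen route. CO is a toxic gas, and capture of the acylpalladium by a hydroxyl across a 31-atom ring must compete with intermolecular alkoxycarbonylation.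
- Comparison: the alternative's key step is a catalytic oxidative addition, insertion and acyl capture and is the more bond-forming; the chosen key step is a carbanion 1,3-elimination followed by SO2 extrusion. The chosen plan is clearly shorter overall because both of its carbon chains are purchased.

Alternative 2: The cut is the C18–C19 single bond, seen as the central bond of a 1,3-diyne. Octadec-17-ynoic acid A3 and dodec-11-yn-1-ol A4 would be esterified to dodec-11-yn-1-yl octadec-17-ynoate A5. Oxidative coupling with Cu(OAc)2 in pyridine at high dilution, in which divalent copper oxidises the two copper acetylides, would give oxacyclohentriaconta-18,20-diyn-2-one A6; exhaustive hydrogenation would give 11.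
- In its favour: three operations from two terminal alkynes against six in the chosen plan, conditions that are gentle towards the lactone, and a ring closure of long standing for large rings. On step count and on safety of the lactone it is better than the chosen plan.
- Equal: both plans place an erasable functional group at an arbitrary position of the chain, and both face oligomerisation at finite dilution.
- Against it here: A3 is a costly speciality chemical and A4 is less common than the bromo and thiol building blocks. The coupling needs a large excess of copper salt in large volumes of pyridine, and the diyne takes up four equivalents of hydrogen.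
- Comparison: the alternative couples two sp carbons oxidatively; the chosen plan closes its ring by a thiolate SN2 reaction with fixed one-to-one stoichiometry and then contracts it irreversibly. The chosen plan is preferable on cost and availability of starting materials, the alternative on length.

Alternative 3: The cut removes two double bonds, C11=C12 and C26=C27, dividing the ring into a 16-membered unsaturated lactone and a 15-membered cycloalkene. (12E)-Oxacyclohexadec-12-en-2-one A7 and (E)-cyclopentadecene A8 would be treated with (H2IMes)(PCy3)Cl2Ru=CHPh, the second-generation Grubbs catalyst. The alkylidene opens one ring, the new chain-end carbene engages the other ring and back-bites, giving (12E,27E)-oxacyclohentriaconta-12,27-dien-2-one A9; hydrogenation would give 11.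
- In its favour: two operations, complete atom economy, and A7 is a bulk fragrance chemical. Any one-to-one combination of the two rings has 31 ring atoms, so positional and geometric alkene isomers would converge on hydrogenation. On nominal step count and atom economy it is better than the chosen plan.
- Against it here: neither ring is strained, so nothing drives the merger. Ring opening and closing are reversible, so self-combination of each cycloalkene and open-ended oligomerisation compete statistically, and dilution favours return to the smaller rings. Double-bond migration by ruthenium hydrides would create ring-size homologues that are nearly inseparable from 11 after hydrogenation. A8 is not a stock item and would itself have to be made.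
- Comparison: the alternative runs under thermodynamic control with the desired ring not the energy minimum. The chosen plan makes each bond in a directed, irreversible event and gives one ring size only, at the cost of more steps and stoichiometric reagents.

Key step: step 5

Remarks on the chemistry:
- Bond labels such as C8–C9 count from the carbonyl carbon as C1; compound names use ring locants (O1, carbonyl C2), in which the same bond is C9–C10.
- Chlorination next to sulfur cannot distinguish C9 from C11 of ring 5, so 6, 7 and 8 are expected as mixtures of 11-chloro and 9-chloro regioisomers, each racemic. Both give the same alkene, and the 11-chloro isomer is written to represent the mixture.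
- Docosane-1,22-diol and 8-sulfanyloctanoic acid are taken as catalogue chemicals.

**Step 1**
Reactants: 1 docosane-1,22-diol
Product: 2 22-bromodocosan-1-ol
Conditions: 48% aq. HBr (1.2 equiv), toluene, reflux
Reagents that add atoms: hydrogen bromide, Br
Why: Monobromination of a symmetrical alpha,omega-diol by SN2 substitution of a protonated hydroxyl; with a small excess of aqueous HBr in toluene the reaction should stop largely at the bromo alcohol, which leaves the polar acid phase, and residual diol and dibromide differ enough in polarity to be removed by crystallisation or chromatography.

**Step 2**
Reactants: 2 22-bromodocosan-1-ol; 3 8-sulfanyloctanoic acid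
Product: 4 22-bromodocosyl 8-sulfanyloctanoate
Conditions: TsOH·H2O (5 mol%), toluene, reflux, Dean–Stark trap, N2
Reagents that add atoms: none
Why: Fischer esterification driven by azeotropic removal of water; under acid-catalysed equilibrium conditions oxygen is acylated because thioester formation is thermodynamically disfavoured, and the neutral thiol is too poor a nucleophile in toluene to displace the primary bromide, whereas a carbodiimide coupling would acylate sulfur.

**Step 3**
Reactants: 4 22-bromodocosyl 8-sulfanyloctanoate
Product: 5 1-oxa-10-thiacyclodotriacontan-2-one
Conditions: Cs2CO3 (2 equiv), degassed DMF, 50 °C, syringe-pump addition of 4 over 12 h (final ca. 1 mM), Ar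
Reagents that add atoms: none
Why: Intramolecular SN2 S-alkylation of a cesium thiolate by the primary bromide (thioether macrocyclisation) under pseudo-high dilution; the soft, weakly ion-paired thiolate reacts fast at low stationary concentration, the carbonate does not harm the ester, and the strain-free 32-membered ring closes in exo-tet fashion.

**Step 4**
Reactants: 5 1-oxa-10-thiacyclodotriacontan-2-one
Product: 8 11-chloro-1-oxa-10-thiacyclodotriacontan-2-one 10,10-dioxide (racemic), via alpha-chloro sulfide 6 (not isolated), via alpha-chloro sulfoxide 7 (not isolated)
Conditions: NCS (1.05 equiv), CH2Cl2, 0 °C → rt; then mCPBA (2.5 equiv), 0 °C → rt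
Reagents that add atoms: N-chlorosuccinimide (NCS), O=C1CCC(=O)N1Cl; 3-chloroperoxybenzoic acid (mCPBA), OOC(=O)c1cccc(Cl)c1
Why: Alpha-chlorination of a dialkyl sulfide by NCS (S-chlorosulfonium salt, loss of HCl to a thionium ion, return of chloride; a Pummerer-type process), then peracid oxidation through the sulfoxide to the sulfone; both reagents ignore the lactone and its neighbouring CH2, and the racemic chlorine-bearing stereocentre is destroyed in step 5.

**Step 5**
Reactants: 8 11-chloro-1-oxa-10-thiacyclodotriacontan-2-one 10,10-dioxide
Product: 10 (9E)-oxacyclohentriacont-9-en-2-one, via trans-episulfone 9 (not isolated)
Conditions: KOt-Bu (3 equiv), THF (5 mM), –40 °C → 0 °C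
Reagents that add atoms: none
Why: Ramberg–Bäcklund reaction: KOt-Bu reversibly removes a proton from C9, the alpha-prime carbon of 8, and the carbanion displaces chloride from C11 across sulfur in a 1,3-elimination (3-exo-tet) to give episulfone 9, which loses SO2 in a cheletropic step and joins the two former alpha carbons as C9=C10 of 10 (C8=C9 when counted from the carbonyl carbon). The closest known reaction type is the base-induced ring contraction of cyclic alpha-halo sulfones to cycloalkenes, macrocyclic cases included. The only ring closed directly is the three-membered thiirane dioxide; the 31-membered ring arises by contraction of the 32-membered one, not by end-to-end closure, so it carries no entropic penalty, and moderate dilution serves only to suppress bimolecular reactions of the lactone. No stereocentre remains: the two carbon stereocentres of 9 vanish with SO2, and the alkene geometry, expected to be mainly E because the strong base equilibrates 9 to its trans form before extrusion, is removed in step 6. The selectivity needed is chemoselectivity against the lactone: with chlorine already in place no halogen donor is present to trap the lactone enolate, enolisation at C3 is reversible and leads nowhere, the hindered tert-butoxide adds only slowly to the carbonyl at low temperature, and the sulfonyl carbanion is consumed irreversibly. Regioselectivity is not needed, since either chloro regioisomer of 8 delivers the same C=C bond.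

**Step 6**
Reactants: 10 (9E)-oxacyclohentriacont-9-en-2-one
Product: 11 oxacyclohentriacontan-2-one
Conditions: H2 (1 atm), 10% Pd/C, EtOAc, rt
Reagents that add atoms: none
Why: Heterogeneous catalytic hydrogenation of an unhindered disubstituted alkene; the lactone is inert, both alkene geometries give the same saturated ring, and chromatography of 10 beforehand removes sulfur-containing traces that could poison the catalyst.

**Compound list**

1 | docosane-1,22-diol | OCCCCCCCCCCCCCCCCCCCCCCO | starting material
2 | 22-bromodocosan-1-ol | OCCCCCCCCCCCCCCCCCCCCCCBr | intermediate
3 | 8-sulfanyloctanoic acid (8-mercaptooctanoic acid) | OC(=O)CCCCCCCS | starting material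
4 | 22-bromodocosyl 8-sulfanyloctanoate | SCCCCCCCC(=O)OCCCCCCCCCCCCCCCCCCCCCCBr | intermediate
5 | 1-oxa-10-thiacyclodotriacontan-2-one | O=C1CCCCCCCSCCCCCCCCCCCCCCCCCCCCCCO1 | intermediate
6 | 11-chloro-1-oxa-10-thiacyclodotriacontan-2-one (racemic; represents the C9/C11 regioisomer pair; not isolated) | O=C1CCCCCCCSC(Cl)CCCCCCCCCCCCCCCCCCCCCO1 | intermediate
7 | 11-chloro-1-oxa-10-thiacyclodotriacontan-2-one 10-oxide (mixture of diastereomers, each racemic; not isolated) | O=C1CCCCCCCS(=O)C(Cl)CCCCCCCCCCCCCCCCCCCCCO1 | intermediate
8 | 11-chloro-1-oxa-10-thiacyclodotriacontan-2-one 10,10-dioxide (racemic; represents the C9/C11 regioisomer pair) | O=C1CCCCCCCS(=O)(=O)C(Cl)CCCCCCCCCCCCCCCCCCCCCO1 | intermediate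
9 | rac-(1R,31R)-9-oxa-32-thiabicyclo[29.1.0]dotriacontan-8-one 32,32-dioxide (trans-episulfone, one enantiomer drawn; not isolated) | O=C1CCCCCC[C@@H]2[C@@H](CCCCCCCCCCCCCCCCCCCCCO1)S2(=O)=O | intermediate
10 | (9E)-oxacyclohentriacont-9-en-2-one | O=C1CCCCCC/C=C/CCCCCCCCCCCCCCCCCCCCCO1 | intermediate
11 | oxacyclohentriacontan-2-one | O=C1CCCCCCCCCCCCCCCCCCCCCCCCCCCCCO1 | target

Total step count: 6. Longest linear sequence: 6 steps (1 to 11).

**Steps least certain to work**

Step 5 (key step). The 1,3-elimination of chloride may be slow at the low temperature chosen to protect the lactone. On warming, tert-butoxide may then open the ring by transesterification, or the lactone enolate may condense with a second molecule, before SO2 is extruded. Fallback, setting out from 8 and returning at 11: give up the contraction on the intact ring. Heating 8 with KOH in aqueous dioxane should saponify the lactone and run the Ramberg–Bäcklund reaction on the open-chain carboxylate, where no ester is left to suffer, giving (8Z)-30-hydroxytriacont-8-enoic acid F1 (the Z form is expected to predominate with aqueous hydroxide, and the geometry is of no consequence). Hydrogenation over 10% Pd/C would give 30-hydroxytriacontanoic acid F2. Yamaguchi macrolactonisation (2,4,6-trichlorobenzoyl chloride, Et3N, then DMAP in toluene at high dilution) through 30-hydroxytriacontanoic 2,4,6-trichlorobenzoic anhydride F3 would then close the ring to 11.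

Step 3. Intermolecular S-alkylation to linear and cyclic oligomers, or oxidative coupling of the thiol by traces of oxygen, may outrun ring closure if the stationary concentration is not kept low. Fallback, setting out from 2 (with 3) and returning at 5: form the C–S bond intermolecularly and close the ring at the ester. Alkylation of the dianion of 3 (NaOH, 2.1 equiv, EtOH/THF) by 2 should give 8-[(22-hydroxydocosyl)sulfanyl]octanoic acid F4. Yamaguchi macrolactonisation through 8-[(22-hydroxydocosyl)sulfanyl]octanoic 2,4,6-trichlorobenzoic anhydride F5 would then deliver 5.

Step 4. The alpha-chloro sulfide is hydrolytically labile; adventitious water would cleave the ring at the C–S bond. Loss of HCl to a vinyl sulfide or a second chlorination can also occur before the oxidant is added. Fallback, setting out from 5 and returning at 10: oxidise 5 directly with mCPBA to 1-oxa-10-thiacyclodotriacontan-2-one 10,10-dioxide F6. F6 would then be halogenated and contracted in one flask (KOH on Al2O3, CBr2F2, t-BuOH/CH2Cl2) through 11-bromo-1-oxa-10-thiacyclodotriacontan-2-one 10,10-dioxide F7 and episulfone 9 to 10. This is the second choice because the halogen donor and hydroxide share the flask with the enolisable lactone.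

Step 2. Adventitious S-acylation or air oxidation of the thiol during prolonged heating would reduce the amount of usable 4. Fallback, setting out from 2 and returning at 5: avoid the free thiol. Acid-catalysed esterification of 2 with 8-bromooctanoic acid should give 22-bromodocosyl 8-bromooctanoate F8. Double alkylation of Na2S·9H2O (DMF, simultaneous slow addition at high dilution) would then close the sulfide ring to 5. The price is less control of stoichiometry and a more basic medium.

**Further compounds**

F1 | step 5 | (8Z)-30-hydroxytriacont-8-enoic acid | OC(=O)CCCCCC/C=C\CCCCCCCCCCCCCCCCCCCCCO
F2 | step 5 | 30-hydroxytriacontanoic acid | OC(=O)CCCCCCCCCCCCCCCCCCCCCCCCCCCCCO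
F3 | step 5 | 30-hydroxytriacontanoic 2,4,6-trichlorobenzoic anhydride | OCCCCCCCCCCCCCCCCCCCCCCCCCCCCCC(=O)OC(=O)c1c(Cl)cc(Cl)cc1Cl
F4 | step 3 | 8-[(22-hydroxydocosyl)sulfanyl]octanoic acid | OC(=O)CCCCCCCSCCCCCCCCCCCCCCCCCCCCCCO
F5 | step 3 | 8-[(22-hydroxydocosyl)sulfanyl]octanoic 2,4,6-trichlorobenzoic anhydride | OCCCCCCCCCCCCCCCCCCCCCCSCCCCCCCC(=O)OC(=O)c1c(Cl)cc(Cl)cc1Cl
F6 | step 4 | 1-oxa-10-thiacyclodotriacontan-2-one 10,10-dioxide | O=C1CCCCCCCS(=O)(=O)CCCCCCCCCCCCCCCCCCCCCCO1
F7 | step 4 | 11-bromo-1-oxa-10-thiacyclodotriacontan-2-one 10,10-dioxide (racemic; represents the C9/C11 regioisomer pair) | O=C1CCCCCCCS(=O)(=O)C(Br)CCCCCCCCCCCCCCCCCCCCCO1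
F8 | step 2 | 22-bromodocosyl 8-bromooctanoate | BrCCCCCCCC(=O)OCCCCCCCCCCCCCCCCCCCCCCBr
A1 | alternative 1 | (28E)-29-iodononacos-28-en-1-ol | OCCCCCCCCCCCCCCCCCCCCCCCCCCC/C=C/I
A2 | alternative 1 | (3E)-oxacyclohentriacont-3-en-2-one | O=C1/C=C/CCCCCCCCCCCCCCCCCCCCCCCCCCCO1
A3 | alternative 2 | octadec-17-ynoic acid | OC(=O)CCCCCCCCCCCCCCCC#C
A4 | alternative 2 | dodec-11-yn-1-ol | OCCCCCCCCCCC#C
A5 | alternative 2 | dodec-11-yn-1-yl octadec-17-ynoate | C#CCCCCCCCCCCCCCCCC(=O)OCCCCCCCCCCC#C
A6 | alternative 2 | oxacyclohentriaconta-18,20-diyn-2-one | O=C1CCCCCCCCCCCCCCCC#CC#CCCCCCCCCCCO1
A7 | alternative 3 | (12E)-oxacyclohexadec-12-en-2-one | O=C1CCCCCCCCC/C=C/CCCO1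
A8 | alternative 3 | (E)-cyclopentadecene | C1CCCCCCCCCCCC/C=C/1
A9 | alternative 3 | (12E,27E)-oxacyclohentriaconta-12,27-dien-2-one | O=C1CCCCCCCCC/C=C/CCCCCCCCCCCCC/C=C/CCCO1
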